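**Retrosynthetic overview**

- The target (2S)-flavanone is reached last by fluoride removal of two aryl silyl ethers, preceded by Heck attachment of the (E)-3-hydroxy-3-methylbut-1-enyl chain at C3' of a 3'-bromoflavanone; the bromine is kept until then because a free alcohol or a second alkene would intercept the carbenoid.
- Rings A and B are bought as arenes. Ring C is the only ring formed, by making the C2–C3 bond: a rhodium carbenoid at C3, generated from a ring A diazomethyl ketone (C4=O), inserts into a C–H bond of the OCH2 group of the ring B benzyl ether.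
- The feature used: C2 is a CH bonded to ring oxygen O1 and to C1' of ring B. In the open ether its two C–H bonds are hydridic (α to oxygen and benzylic) and lie six atoms from the diazo carbon across C4, C4a, C8a and O1. Ring B itself is close to electron-neutral at this stage (Br at C3', twisted OMe at C4'), so the activation comes from O1 and the benzylic position.
- The diazoketone comes from the methyl ketone by detrifluoroacetylative diazo transfer; the methyl ketone comes from Mitsunobu etherification of 2,4-bis-silylated trihydroxyacetophenone with the ring B benzyl alcohol.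
- The ring B alcohol comes from 3-bromo-4-hydroxybenzaldehyde by O-allylation, Claisen rearrangement, O-methylation, cross-metathesis with 2-methylbut-2-ene and reduction.

Key step: step 9

Assumption: Rh2(PTTL)4 is used as the enantiomer that delivers the 2S product at this benzylic ether methylene; the sense is to be confirmed on a small scale.

**Route**

Step 1
Reactants: 1 3-bromo-4-hydroxybenzaldehyde; 2 allyl bromide (3-bromoprop-1-ene)
Product: 3 3-bromo-4-(prop-2-enyloxy)benzaldehyde
Conditions: K2CO3, acetone, reflux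
Reagents that add atoms: none
Why: Williamson etherification, in which the phenoxide formed with K2CO3 should displace bromide from the allylic halide by SN2 while the aldehyde and the aryl bromide stay inert.

Step 2
Reactants: 3 3-bromo-4-(prop-2-enyloxy)benzaldehyde
Product: 4 3-bromo-4-hydroxy-5-(prop-2-enyl)benzaldehyde
Conditions: N,N-diethylaniline, 195 °C, Ar, sealed tube
Reagents that add atoms: none
Why: Aromatic Claisen rearrangement, in which the thermal [3,3]-sigmatropic shift should deliver the allyl group to C5, the only ortho position that carries hydrogen, followed by rearomatisation to the phenol.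

Step 3
Reactants: 4 3-bromo-4-hydroxy-5-(prop-2-enyl)benzaldehyde
Product: 5 3-bromo-4-methoxy-5-(prop-2-enyl)benzaldehyde
Conditions: MeI, K2CO3, DMF, rt
Reagents that add atoms: iodomethane, CI
Why: Williamson O-methylation, which should proceed at the doubly ortho-substituted phenoxide because the electrophile is small.

Step 4
Reactants: 5 3-bromo-4-methoxy-5-(prop-2-enyl)benzaldehyde; 6 2-methylbut-2-ene
Product: 7 3-bromo-4-methoxy-5-(3-methylbut-2-enyl)benzaldehyde
Conditions: second-generation Grubbs catalyst RuCl2(=CHPh)(H2IMes)(PCy3) (3 mol%), 2-methylbut-2-ene/CH2Cl2, 40 °C, sealed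
Reagents that add atoms: none
Why: Olefin cross-metathesis, in which a large excess of the trisubstituted alkene should exchange the terminal CH2 for an isopropylidene group with release of propene, tolerating the aldehyde and aryl bromide and raising no E/Z question.

Step 5
Reactants: 7 3-bromo-4-methoxy-5-(3-methylbut-2-enyl)benzaldehyde
Product: 8 [3-bromo-4-methoxy-5-(3-methylbut-2-enyl)phenyl]methanol
Conditions: NaBH4, MeOH, 0 °C
Reagents that add atoms: none
Why: Borohydride reduction of the aldehyde, which should leave the aryl bromide, the methyl ether and the trisubstituted alkene untouched.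

Step 6
Reactants: 9 2',4',6'-trihydroxyacetophenone (anhydrous)
Product: 10 1-[2,4-bis(tert-butyldimethylsilyloxy)-6-hydroxyphenyl]ethanone
Conditions: TBSCl (2.1 equiv), imidazole, DMF, 0 °C to rt
Reagents that add atoms: tert-butyldimethylsilyl chloride, CC(C)(C)[Si](C)(C)Cl
Why: Selective phenol silylation, in which the 4-OH and one of the two equivalent ortho OH groups should react, after which the last OH is held in a hydrogen bond to the acetyl oxygen and resists the bulky silyl chloride.

Step 7
Reactants: 10 1-[2,4-bis(tert-butyldimethylsilyloxy)-6-hydroxyphenyl]ethanone; 8 [3-bromo-4-methoxy-5-(3-methylbut-2-enyl)phenyl]methanol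
Product: 11 1-{2-[(3-bromo-4-methoxy-5-(3-methylbut-2-enyl)phenyl)methoxy]-4,6-bis(tert-butyldimethylsilyloxy)phenyl}ethanone
Conditions: PPh3, DIAD, THF, 0 °C to rt
Reagents that add atoms: none
Why: Mitsunobu etherification, in which the acidic chelated phenol should be O-alkylated by the primary benzylic alcohol activated as its oxyphosphonium salt, under neutral conditions that spare the base-labile aryl silyl ethers.

Step 8
Reactants: 11 1-{2-[(3-bromo-4-methoxy-5-(3-methylbut-2-enyl)phenyl)methoxy]-4,6-bis(tert-butyldimethylsilyloxy)phenyl}ethanone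
Product: 13 2-diazo-1-{2-[(3-bromo-4-methoxy-5-(3-methylbut-2-enyl)phenyl)methoxy]-4,6-bis(tert-butyldimethylsilyloxy)phenyl}ethanone, via trifluoroacetyl diketone 12 (not isolated)
Conditions: LiN(SiMe3)2, THF, −78 °C; CF3CO2CH2CF3, −78 °C; cold 5% aq HCl work-up; then MsN3, Et3N, H2O (1 equiv), MeCN, rt; NaHCO3 wash
Reagents that add atoms: methanesulfonyl azide, CS(=O)(=O)N=[N+]=[N-] (the two diazo nitrogen atoms of 13); 2,2,2-trifluoroethyl trifluoroacetate, O=C(OCC(F)(F)F)C(F)(F)F (the trifluoroacetyl group of 12, lost again on diazo transfer)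
Why: Detrifluoroacetylative diazo transfer (a Regitz-type transfer with acyl activation), in which the kinetic lithium enolate of the methyl ketone should be C-acylated at −78 °C, the activated 1,3-diketone should accept the diazo group from the sulfonyl azide, and the trifluoroacetyl group should leave as the N-acylsulfonamide.

Step 9
Reactants: 13 2-diazo-1-{2-[(3-bromo-4-methoxy-5-(3-methylbut-2-enyl)phenyl)methoxy]-4,6-bis(tert-butyldimethylsilyloxy)phenyl}ethanone
Product: 14 (2S)-2-[3-bromo-4-methoxy-5-(3-methylbut-2-enyl)phenyl]-5,7-bis(tert-butyldimethylsilyloxy)chroman-4-one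
Conditions: Rh2(PTTL)4 (dirhodium tetrakis[N-phthaloyl-tert-leucinate], 2 mol%), CH2Cl2, 0 °C, 13 added by syringe pump over 2 h, Ar
Reagents that add atoms: none
Why: The divalent rhodium paddlewheel should expel N2 from the diazoketone to give a rhodium-bound acylcarbene at C3, which engages one C2–H bond of the OCH2 group in a concerted three-centre transition state with hydride character at hydrogen, so that C2–C3 forms on the face the hydrogen leaves (retention). The closest known reaction type is the chiral dirhodium carboxylate-catalysed intramolecular C–H insertion of 2-alkoxyaryl α-diazoketones to chroman-4-ones. Ring C closes in the 1,6-mode as a six-membered ring (C3, C4, C4a, C8a, O1, C2); the usual five-membered alternative is absent because the fifth atom of the tether is O1, which carries no hydrogen. C2 becomes stereogenic by selection between the two enantiotopic hydrogens of the OCH2 group inside the chiral pocket of the four phthalimido-tert-leucinate ligands, the catalyst enantiomer being the one that gives 2S. The step needs insertion to win over attack on the lone pair of O1 (five-membered oxonium ylide, then 1,2-benzyl shift to a 2-benzylbenzofuran-3-one), over attack on the ortho silyl ether oxygen, over addition to ring B or the prenyl alkene and over carbene dimerisation. This should be secured by the doubly activated C2–H bond, by the low basicity of O1 (its lone pair is delocalised into the acyl-bearing ring A), by the bulk of the silyl group, by the remote position of the alkene, by a carboxylate rather than a copper or perfluorocarboxylate catalyst, and by slow addition at high dilution.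

Step 10
Reactants: 14 (2S)-2-[3-bromo-4-methoxy-5-(3-methylbut-2-enyl)phenyl]-5,7-bis(tert-butyldimethylsilyloxy)chroman-4-one; 15 2-methylbut-3-en-2-ol
Product: 16 (2S)-5,7-bis(tert-butyldimethylsilyloxy)-2-{3-[(E)-3-hydroxy-3-methylbut-1-enyl]-4-methoxy-5-(3-methylbut-2-enyl)phenyl}chroman-4-one
Conditions: Pd[P(t-Bu)3]2 (5 mol%), Cy2NMe, 15 (3 equiv), 1,4-dioxane, rt to 45 °C
Reagents that add atoms: none
Why: Mizoroki–Heck reaction, in which oxidative addition of zerovalent palladium into the aryl C–Br bond, insertion of the terminal alkene and β-hydride elimination (the carbinol carbon has no hydrogen) should give only the E-styrenyl tertiary alcohol, the bulky electron-rich phosphine with a hindered amine allowing a temperature low enough that the base-sensitive C2 centre is not opened and epimerised.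

Step 11
Reactants: 16 (2S)-5,7-bis(tert-butyldimethylsilyloxy)-2-{3-[(E)-3-hydroxy-3-methylbut-1-enyl]-4-methoxy-5-(3-methylbut-2-enyl)phenyl}chroman-4-one
Product: 17 (2S)-5,7-dihydroxy-2-{3-[(E)-3-hydroxy-3-methylbut-1-enyl]-4-methoxy-5-(3-methylbut-2-enyl)phenyl}chroman-4-one (EANPDB:LEGU_00041)
Conditions: Et3N·3HF, THF, rt
Reagents that add atoms: none
Why: Fluoride cleavage of both aryl silyl ethers in a weakly acidic buffered medium, which should free the 5- and 7-hydroxyl groups without generating phenoxide (no retro-oxa-Michael opening at C2) and without ionising the tertiary allylic alcohol.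

**Compound list**

1 | 3-bromo-4-hydroxybenzaldehyde | O=Cc1ccc(O)c(Br)c1 | starting material
2 | allyl bromide (3-bromoprop-1-ene) | C=CCBr | starting material
3 | 3-bromo-4-(prop-2-enyloxy)benzaldehyde | O=Cc1ccc(OCC=C)c(Br)c1 | intermediate
4 | 3-bromo-4-hydroxy-5-(prop-2-enyl)benzaldehyde | O=Cc1cc(Br)c(O)c(CC=C)c1 | intermediate
5 | 3-bromo-4-methoxy-5-(prop-2-enyl)benzaldehyde | O=Cc1cc(Br)c(OC)c(CC=C)c1 | intermediate
6 | 2-methylbut-2-ene | CC=C(C)C | starting material
7 | 3-bromo-4-methoxy-5-(3-methylbut-2-enyl)benzaldehyde | O=Cc1cc(Br)c(OC)c(CC=C(C)C)c1 | intermediate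
8 | [3-bromo-4-methoxy-5-(3-methylbut-2-enyl)phenyl]methanol | OCc1cc(Br)c(OC)c(CC=C(C)C)c1 | intermediate
9 | 2',4',6'-trihydroxyacetophenone | CC(=O)c1c(O)cc(O)cc1O | starting material
10 | 1-[2,4-bis(tert-butyldimethylsilyloxy)-6-hydroxyphenyl]ethanone | CC(=O)c1c(O)cc(O[Si](C)(C)C(C)(C)C)cc1O[Si](C)(C)C(C)(C)C | intermediate
11 | 1-{2-[(3-bromo-4-methoxy-5-(3-methylbut-2-enyl)phenyl)methoxy]-4,6-bis(tert-butyldimethylsilyloxy)phenyl}ethanone | CC(=O)c1c(OCc2cc(Br)c(OC)c(CC=C(C)C)c2)cc(O[Si](C)(C)C(C)(C)C)cc1O[Si](C)(C)C(C)(C)C | intermediate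
12 | 1-{2-[(3-bromo-4-methoxy-5-(3-methylbut-2-enyl)phenyl)methoxy]-4,6-bis(tert-butyldimethylsilyloxy)phenyl}-4,4,4-trifluorobutane-1,3-dione | O=C(CC(=O)C(F)(F)F)c1c(OCc2cc(Br)c(OC)c(CC=C(C)C)c2)cc(O[Si](C)(C)C(C)(C)C)cc1O[Si](C)(C)C(C)(C)C | intermediate
13 | 2-diazo-1-{2-[(3-bromo-4-methoxy-5-(3-methylbut-2-enyl)phenyl)methoxy]-4,6-bis(tert-butyldimethylsilyloxy)phenyl}ethanone | [N-]=[N+]=CC(=O)c1c(OCc2cc(Br)c(OC)c(CC=C(C)C)c2)cc(O[Si](C)(C)C(C)(C)C)cc1O[Si](C)(C)C(C)(C)C | intermediate
14 | (2S)-2-[3-bromo-4-methoxy-5-(3-methylbut-2-enyl)phenyl]-5,7-bis(tert-butyldimethylsilyloxy)chroman-4-one | COc1c(Br)cc([C@@H]2CC(=O)c3c(O[Si](C)(C)C(C)(C)C)cc(O[Si](C)(C)C(C)(C)C)cc3O2)cc1CC=C(C)C | intermediate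
15 | 2-methylbut-3-en-2-ol | C=CC(C)(C)O | starting material
16 | (2S)-5,7-bis(tert-butyldimethylsilyloxy)-2-{3-[(E)-3-hydroxy-3-methylbut-1-enyl]-4-methoxy-5-(3-methylbut-2-enyl)phenyl}chroman-4-one | COc1c(/C=C/C(C)(C)O)cc([C@@H]2CC(=O)c3c(O[Si](C)(C)C(C)(C)C)cc(O[Si](C)(C)C(C)(C)C)cc3O2)cc1CC=C(C)C | intermediate
17 | (2S)-5,7-dihydroxy-2-{3-[(E)-3-hydroxy-3-methylbut-1-enyl]-4-methoxy-5-(3-methylbut-2-enyl)phenyl}chroman-4-one | COc1c(/C=C/C(C)(C)O)cc([C@@H]2CC(=O)c3c(O)cc(O)cc3O2)cc1CC=C(C)C | target

**Step count**

Total: 11 steps. Longest linear sequence: 10 steps (steps 1–5 and 7–11, from 3-bromo-4-hydroxybenzaldehyde); step 6 is the one-step side branch.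

**Steps most likely to fail**

1. Step 9. The carbenoid may be diverted to the oxonium ylide at O1 followed by 1,2-benzyl migration, or may dimerise, and the catalyst may discriminate the two enantiotopic hydrogens insufficiently. The fallback sets out from ketone 10 and aldehyde 7 and returns at 14, closing ring C through O1–C2 instead. The dilithium phenoxide–enolate of 10 (LiN(SiMe3)2, 2.2 equiv, THF, −78 °C) should add to 7 to give the racemic aldol 1-[2,4-bis(tert-butyldimethylsilyloxy)-6-hydroxyphenyl]-3-[3-bromo-4-methoxy-5-(3-methylbut-2-enyl)phenyl]-3-hydroxypropan-1-one F1. Intramolecular Mitsunobu etherification (PPh3, DIAD, THF, 0 °C) should then give racemic 2-[3-bromo-4-methoxy-5-(3-methylbut-2-enyl)phenyl]-5,7-bis(tert-butyldimethylsilyloxy)chroman-4-one F2. Preparative HPLC on a cellulose tris(3,5-dimethylphenylcarbamate) phase should separate the enantiomers and give 14.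

2. Step 8. In the lithium enolate the ortho silyl group may migrate from the aryl oxygen to the enolate oxygen, and a silyl ether may be lost under the amine/water conditions of the transfer. The fallback sets out from alcohol 8 and returns at 13 with no enolate on the way. Commercial 2,4,6-trihydroxybenzaldehyde F3 is bis-silylated as in step 6 (TBSCl, imidazole, DMF, 0 °C) to 2,4-bis(tert-butyldimethylsilyloxy)-6-hydroxybenzaldehyde F4. Mitsunobu etherification with 8 (PPh3, DIAD, THF) should give 2-[(3-bromo-4-methoxy-5-(3-methylbut-2-enyl)phenyl)methoxy]-4,6-bis(tert-butyldimethylsilyloxy)benzaldehyde F5. Pinnick oxidation (NaClO2, NaH2PO4, excess 2-methylbut-2-ene, t-BuOH/H2O) should give 2-[(3-bromo-4-methoxy-5-(3-methylbut-2-enyl)phenyl)methoxy]-4,6-bis(tert-butyldimethylsilyloxy)benzoic acid F6. Neutral activation with 1-chloro-N,N,2-trimethylprop-1-en-1-amine (CH2Cl2, 0 °C) should give 2-[(3-bromo-4-methoxy-5-(3-methylbut-2-enyl)phenyl)methoxy]-4,6-bis(tert-butyldimethylsilyloxy)benzoyl chloride F7, which is added to diazomethane (2.5 equiv, Et2O, 0 °C) to give 13.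

3. Step 10. Amine and warmth may open ring C at O1–C2 (retro-oxa-Michael) and erode the configuration at C2, oxidative addition into the hindered aryl bromide may be slow, and a palladium hydride may shift the prenyl double bond. The fallback sets out from 14 and returns at 16. Commercial 2-methylbut-3-yn-2-ol F8 is hydrostannylated (Bu3SnH, AIBN, 80 °C) to (E)-2-methyl-4-(tributylstannyl)but-3-en-2-ol F9. A base-free Stille coupling of 14 with F9 (Pd(PPh3)4, toluene, 80 °C) should then give 16 without amine and without a palladium hydride.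

**Further compounds**

F1 | step 9 | 1-[2,4-bis(tert-butyldimethylsilyloxy)-6-hydroxyphenyl]-3-[3-bromo-4-methoxy-5-(3-methylbut-2-enyl)phenyl]-3-hydroxypropan-1-one (racemic) | O=C(CC(O)c1cc(Br)c(OC)c(CC=C(C)C)c1)c1c(O)cc(O[Si](C)(C)C(C)(C)C)cc1O[Si](C)(C)C(C)(C)C
F2 | step 9 | racemic 2-[3-bromo-4-methoxy-5-(3-methylbut-2-enyl)phenyl]-5,7-bis(tert-butyldimethylsilyloxy)chroman-4-one | COc1c(Br)cc(C2CC(=O)c3c(O[Si](C)(C)C(C)(C)C)cc(O[Si](C)(C)C(C)(C)C)cc3O2)cc1CC=C(C)C
F3 | step 8 | 2,4,6-trihydroxybenzaldehyde (purchased) | O=Cc1c(O)cc(O)cc1O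
F4 | step 8 | 2,4-bis(tert-butyldimethylsilyloxy)-6-hydroxybenzaldehyde | O=Cc1c(O)cc(O[Si](C)(C)C(C)(C)C)cc1O[Si](C)(C)C(C)(C)C
F5 | step 8 | 2-[(3-bromo-4-methoxy-5-(3-methylbut-2-enyl)phenyl)methoxy]-4,6-bis(tert-butyldimethylsilyloxy)benzaldehyde | O=Cc1c(OCc2cc(Br)c(OC)c(CC=C(C)C)c2)cc(O[Si](C)(C)C(C)(C)C)cc1O[Si](C)(C)C(C)(C)C
F6 | step 8 | 2-[(3-bromo-4-methoxy-5-(3-methylbut-2-enyl)phenyl)methoxy]-4,6-bis(tert-butyldimethylsilyloxy)benzoic acid | OC(=O)c1c(OCc2cc(Br)c(OC)c(CC=C(C)C)c2)cc(O[Si](C)(C)C(C)(C)C)cc1O[Si](C)(C)C(C)(C)C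
F7 | step 8 | 2-[(3-bromo-4-methoxy-5-(3-methylbut-2-enyl)phenyl)methoxy]-4,6-bis(tert-butyldimethylsilyloxy)benzoyl chloride | O=C(Cl)c1c(OCc2cc(Br)c(OC)c(CC=C(C)C)c2)cc(O[Si](C)(C)C(C)(C)C)cc1O[Si](C)(C)C(C)(C)C
F8 | step 10 | 2-methylbut-3-yn-2-ol (purchased) | C#CC(C)(C)O
F9 | step 10 | (E)-2-methyl-4-(tributylstannyl)but-3-en-2-ol | CCCC[Sn](CCCC)(CCCC)/C=C/C(C)(C)O
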